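**Plan**
1. Retrosynthesis first removes the two SEM groups, cuts the 4'-O-prenyl ether at O–C, and traces the 5'-(1,1-dimethylallyl) group by a retro-Claisen step to a 4'-O-prenyl ether of a protected (3R)-7,2',4'-trioxygenated isoflavan.
2. C3–H is traced to C3–CHO/C3–CH2OH (decarbonylation with retention), the pyran ring is opened at the aryl ether bond O1–C8a, and then C3–C4 (benzylation) and C3–C1' (malonate arylation) are cut.
3. Enabling feature: C3 already carries the C2H2–O1 arm, so one extra hydroxymethyl at C3 makes the open-chain precursor an achiral 2-aryl-2-(2-bromobenzyl)propane-1,3-diol with two enantiotopic CH2OH arms; coupling one of them to C8a closes the pyran ring and fixes C3 in the same event.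
4. Forward: ring-B aryl bromide + malonate → arylmalonate; benzylation with the ring-A 2-bromobenzyl bromide (fully substituted C3); reduction to the diol; Cu/chiral-diamine desymmetrising O-arylation (pyran ring).
5. Then CH2OH → CHO → H (Rh), debenzylation of 4'-O, O-prenylation, aromatic Claisen to C5', second O-prenylation, fluoride removal of both SEM groups.
6. Stereochemistry: the only stereocentre, C3 (R), comes from ligand-controlled selection between the enantiotopic CH2OH groups during ring closure and is carried through the decarbonylation with retention.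

Key step: step 8

Assumption: SEM = 2-(trimethylsilyl)ethoxymethyl; the sense of induction of the chiral diamine–copper catalyst in step 8 is to be matched to (R)-11 by the choice of ligand antipode, both antipodes being available.

**Step 1**
Reactants: 1 5-(benzyloxy)-2-bromophenol
Product: 2 4-(benzyloxy)-1-bromo-2-(SEM-oxy)benzene
Conditions: NaH, SEMCl, THF, 0 °C → rt
Reagents that add atoms: 2-(trimethylsilyl)ethoxymethyl chloride, C[Si](C)(C)CCOCCl
Why: Williamson-type O-alkylation of the sodium phenoxide with the reactive α-chloro ether masks the future 2'-OH as an acetal that is stable to base, hydride, hydrogenolysis and heat and is removed by fluoride at the end.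

**Step 2**
Reactants: 2 4-(benzyloxy)-1-bromo-2-(SEM-oxy)benzene; 3 diethyl malonate
Product: 4 diethyl 2-[4-(benzyloxy)-2-(SEM-oxy)phenyl]malonate
Conditions: Pd(dba)2 (2 mol %), P(t-Bu)3·HBF4 (4 mol %), K3PO4, toluene, 70 °C
Reagents that add atoms: none
Why: Pd-catalysed α-arylation of a malonate enolate with a bulky electron-rich trialkylphosphine should tolerate the electron-rich ortho-alkoxy aryl bromide and joins the future C3 to C1' of ring B.

**Step 3**
Reactants: 5 2-bromo-4-hydroxybenzaldehyde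
Product: 6 2-bromo-4-(SEM-oxy)benzaldehyde
Conditions: NaH, SEMCl, DMF, 0 °C
Reagents that add atoms: 2-(trimethylsilyl)ethoxymethyl chloride, C[Si](C)(C)CCOCCl
Why: Williamson-type O-alkylation of the phenoxide protects the future 7-OH with the same fluoride-labile group as the 2'-OH.

**Step 4**
Reactants: 6 2-bromo-4-(SEM-oxy)benzaldehyde
Product: 7 [2-bromo-4-(SEM-oxy)phenyl]methanol
Conditions: NaBH4, MeOH, 0 °C
Reagents that add atoms: none
Why: Borohydride reduction of the aryl aldehyde to the benzylic alcohol leaves the aryl bromide and the SEM acetal untouched.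

**Step 5**
Reactants: 7 [2-bromo-4-(SEM-oxy)phenyl]methanol
Product: 8 2-bromo-1-(bromomethyl)-4-(SEM-oxy)benzene
Conditions: CBr4, PPh3, CH2Cl2, 0 °C; used without storage
Reagents that add atoms: carbon tetrabromide, BrC(Br)(Br)Br
Why: The Appel reaction converts the benzylic alcohol into the bromide under neutral conditions that should spare the acid-labile SEM acetal.

**Step 6**
Reactants: 4 diethyl 2-[4-(benzyloxy)-2-(SEM-oxy)phenyl]malonate; 8 2-bromo-1-(bromomethyl)-4-(SEM-oxy)benzene
Product: 9 diethyl 2-[4-(benzyloxy)-2-(SEM-oxy)phenyl]-2-[2-bromo-4-(SEM-oxy)benzyl]malonate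
Conditions: NaH, DMF, 0 °C → 40 °C
Reagents that add atoms: none
Why: SN2 C-alkylation of the stabilised arylmalonate enolate with the reactive benzylic bromide forms C3–C4 and the fully substituted carbon convergently, the aryl bromide being inert.

**Step 7**
Reactants: 9 diethyl 2-[4-(benzyloxy)-2-(SEM-oxy)phenyl]-2-[2-bromo-4-(SEM-oxy)benzyl]malonate
Product: 10 2-[4-(benzyloxy)-2-(SEM-oxy)phenyl]-2-[2-bromo-4-(SEM-oxy)benzyl]propane-1,3-diol
Conditions: LiAlH4, THF, 0 °C → rt; aqueous NaOH work-up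
Reagents that add atoms: none
Why: Hydride reduction of both esters of the non-enolisable disubstituted malonate gives the achiral 1,3-diol at a temperature where the aryl C–Br bond and the SEM ethers should survive.

**Step 8**
Reactants: 10 2-[4-(benzyloxy)-2-(SEM-oxy)phenyl]-2-[2-bromo-4-(SEM-oxy)benzyl]propane-1,3-diol
Product: 11 [(3R)-3-[4-(benzyloxy)-2-(SEM-oxy)phenyl]-7-(SEM-oxy)-3,4-dihydro-2H-chromen-3-yl]methanol
Conditions: CuI (10 mol %), C2-symmetric chiral N,N'-dimethyl-1,2-diphenylethane-1,2-diamine (20 mol %, antipode selected for R), Cs2CO3, MeCN, 60–80 °C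
Reagents that add atoms: none
Why: The Cu(I)–diamine complex binds one of the two alkoxide arms of 10, activates the ortho C–Br bond of ring A and reductively eliminates the C(sp2)–O bond from a Cu(III) aryl alkoxide; the closest known reaction type is the Ullmann-type enantioselective desymmetrising intramolecular O-arylation of prochiral 2-substituted 2-(2-halobenzyl)propane-1,3-diols to 3,3-disubstituted chromans. The pyran ring closes in a six-membered exo mode at the ipso carbon C8a (formally 6-exo-trig, bromide leaving from outside the new ring), helped by the gem-disubstitution at C3. The new quaternary stereocentre C3 is controlled by the chiral ligand on copper, which discriminates the enantiotopic hydroxymethyl groups in the C–Br activation step. The step needs enantiotopic-group selectivity and chemoselectivity for alkoxide coupling: the substrate has a single aryl halide, all phenols are masked, and the remaining CH2OH of 11 has no halide left to react with, so no second cyclisation can erode the selection. The product centre is fully substituted and cannot epimerise under the basic conditions.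

**Step 9**
Reactants: 11 [(3R)-3-[4-(benzyloxy)-2-(SEM-oxy)phenyl]-7-(SEM-oxy)-3,4-dihydro-2H-chromen-3-yl]methanol
Product: 12 (3S)-3-[4-(benzyloxy)-2-(SEM-oxy)phenyl]-7-(SEM-oxy)-3,4-dihydro-2H-chromene-3-carbaldehyde
Conditions: Dess–Martin periodinane, CH2Cl2, rt
Reagents that add atoms: none
Why: Dess–Martin oxidation of the neopentyl primary alcohol gives an aldehyde without α-hydrogen, so C3 cannot epimerise (the descriptor changes to S only through the CIP priorities).

**Step 10**
Reactants: 12 (3S)-3-[4-(benzyloxy)-2-(SEM-oxy)phenyl]-7-(SEM-oxy)-3,4-dihydro-2H-chromene-3-carbaldehyde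
Product: 13 (3R)-3-[4-(benzyloxy)-2-(SEM-oxy)phenyl]-7-(SEM-oxy)-3,4-dihydro-2H-chromene
Conditions: RhCl(PPh3)3 (1.1 equiv), degassed xylenes, 130 °C
Reagents that add atoms: none
Why: Tsuji–Wilkinson decarbonylation (formyl C–H oxidative addition, CO de-insertion, C–H reductive elimination) replaces CHO by H with retention at the migrating carbon, so the helper carbon leaves and C3 should emerge as the (R)-configured tertiary centre of the isoflavan.

**Step 11**
Reactants: 13 (3R)-3-[4-(benzyloxy)-2-(SEM-oxy)phenyl]-7-(SEM-oxy)-3,4-dihydro-2H-chromene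
Product: 14 4-[(3R)-7-(SEM-oxy)-3,4-dihydro-2H-chromen-3-yl]-3-(SEM-oxy)phenol
Conditions: H2 (1 atm), 10 % Pd/C, EtOAc–EtOH, rt
Reagents that add atoms: none
Why: Hydrogenolysis of the aryl benzyl ether frees only the 4'-OH, since the SEM acetals and the non-benzylic C2–O1 bond are inert and no alkene is present yet.

**Step 12**
Reactants: 14 4-[(3R)-7-(SEM-oxy)-3,4-dihydro-2H-chromen-3-yl]-3-(SEM-oxy)phenol; 15 1-bromo-3-methylbut-2-ene
Product: 16 (3R)-3-[4-(3-methylbut-2-enyloxy)-2-(SEM-oxy)phenyl]-7-(SEM-oxy)-3,4-dihydro-2H-chromene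
Conditions: K2CO3, acetone, 50 °C
Reagents that add atoms: none
Why: Williamson O-alkylation of the only free phenol with the allylic bromide gives the aryl prenyl ether needed for the sigmatropic step.

**Step 13**
Reactants: 16 (3R)-3-[4-(3-methylbut-2-enyloxy)-2-(SEM-oxy)phenyl]-7-(SEM-oxy)-3,4-dihydro-2H-chromene
Product: 18 2-(2-methylbut-3-en-2-yl)-5-(SEM-oxy)-4-[(3R)-7-(SEM-oxy)-3,4-dihydro-2H-chromen-3-yl]phenol, via ortho-dienone 17 (not isolated)
Conditions: N,N-diethylaniline, 190 °C, sealed tube, stopped before full conversion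
Reagents that add atoms: none
Why: The aromatic Claisen rearrangement ([3,3] shift with allyl inversion, then tautomerisation of the dienone) should deliver the 1,1-dimethylallyl group to C5' and not C3', because C3' is flanked by two oxygen substituents and a meta donor directs migration to the position para to it, while the basic solvent suppresses acid-induced cyclisation of the ortho-allylphenol.

**Step 14**
Reactants: 18 2-(2-methylbut-3-en-2-yl)-5-(SEM-oxy)-4-[(3R)-7-(SEM-oxy)-3,4-dihydro-2H-chromen-3-yl]phenol; 15 1-bromo-3-methylbut-2-ene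
Product: 19 (3R)-3-[5-(2-methylbut-3-en-2-yl)-4-(3-methylbut-2-enyloxy)-2-(SEM-oxy)phenyl]-7-(SEM-oxy)-3,4-dihydro-2H-chromene
Conditions: K2CO3, DMF, 40 °C
Reagents that add atoms: none
Why: Williamson O-alkylation of the hindered but only free phenoxide with the reactive allylic bromide in a dipolar aprotic solvent restores the 4'-O-prenyl ether.

**Step 15**
Reactants: 19 (3R)-3-[5-(2-methylbut-3-en-2-yl)-4-(3-methylbut-2-enyloxy)-2-(SEM-oxy)phenyl]-7-(SEM-oxy)-3,4-dihydro-2H-chromene
Product: 20 manuifolin D, (3R)-3-[2-hydroxy-5-(2-methylbut-3-en-2-yl)-4-(3-methylbut-2-enyloxy)phenyl]-3,4-dihydro-2H-chromen-7-ol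
Conditions: TBAF (excess), ethylenediamine, DMF, 70 °C; aqueous work-up
Reagents that add atoms: none
Why: Fluoride attack at silicon triggers β-elimination of ethene and collapse of the aryloxymethyl hemiacetal to the phenoxide, a non-acidic deprotection that should leave the acid-sensitive aryl prenyl ether, the tert-allyl group and C3 untouched while the diamine traps the formaldehyde.

**Compound list**
1 | 5-(benzyloxy)-2-bromophenol | Oc1cc(OCc2ccccc2)ccc1Br | starting material
2 | 4-(benzyloxy)-1-bromo-2-(SEM-oxy)benzene | C[Si](C)(C)CCOCOc1cc(OCc2ccccc2)ccc1Br | intermediate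
3 | diethyl malonate | CCOC(=O)CC(=O)OCC | starting material
4 | diethyl 2-[4-(benzyloxy)-2-(SEM-oxy)phenyl]malonate | CCOC(=O)C(C(=O)OCC)c1ccc(OCc2ccccc2)cc1OCOCC[Si](C)(C)C | intermediate
5 | 2-bromo-4-hydroxybenzaldehyde | O=Cc1ccc(O)cc1Br | starting material
6 | 2-bromo-4-(SEM-oxy)benzaldehyde | O=Cc1ccc(OCOCC[Si](C)(C)C)cc1Br | intermediate
7 | [2-bromo-4-(SEM-oxy)phenyl]methanol | OCc1ccc(OCOCC[Si](C)(C)C)cc1Br | intermediate
8 | 2-bromo-1-(bromomethyl)-4-(SEM-oxy)benzene | BrCc1ccc(OCOCC[Si](C)(C)C)cc1Br | intermediate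
9 | diethyl 2-[4-(benzyloxy)-2-(SEM-oxy)phenyl]-2-[2-bromo-4-(SEM-oxy)benzyl]malonate | CCOC(=O)C(Cc1ccc(OCOCC[Si](C)(C)C)cc1Br)(C(=O)OCC)c1ccc(OCc2ccccc2)cc1OCOCC[Si](C)(C)C | intermediate
10 | 2-[4-(benzyloxy)-2-(SEM-oxy)phenyl]-2-[2-bromo-4-(SEM-oxy)benzyl]propane-1,3-diol (achiral) | OCC(CO)(Cc1ccc(OCOCC[Si](C)(C)C)cc1Br)c1ccc(OCc2ccccc2)cc1OCOCC[Si](C)(C)C | intermediate
11 | [(3R)-3-[4-(benzyloxy)-2-(SEM-oxy)phenyl]-7-(SEM-oxy)-3,4-dihydro-2H-chromen-3-yl]methanol | OC[C@@]1(c2ccc(OCc3ccccc3)cc2OCOCC[Si](C)(C)C)COc2cc(OCOCC[Si](C)(C)C)ccc2C1 | intermediate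
12 | (3S)-3-[4-(benzyloxy)-2-(SEM-oxy)phenyl]-7-(SEM-oxy)-3,4-dihydro-2H-chromene-3-carbaldehyde | O=C[C@@]1(c2ccc(OCc3ccccc3)cc2OCOCC[Si](C)(C)C)COc2cc(OCOCC[Si](C)(C)C)ccc2C1 | intermediate
13 | (3R)-3-[4-(benzyloxy)-2-(SEM-oxy)phenyl]-7-(SEM-oxy)-3,4-dihydro-2H-chromene | C[Si](C)(C)CCOCOc1cc(OCc2ccccc2)ccc1[C@@H]1COc2cc(OCOCC[Si](C)(C)C)ccc2C1 | intermediate
14 | 4-[(3R)-7-(SEM-oxy)-3,4-dihydro-2H-chromen-3-yl]-3-(SEM-oxy)phenol | C[Si](C)(C)CCOCOc1cc(O)ccc1[C@@H]1COc2cc(OCOCC[Si](C)(C)C)ccc2C1 | intermediate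
15 | 1-bromo-3-methylbut-2-ene (prenyl bromide) | CC(C)=CCBr | starting material
16 | (3R)-3-[4-(3-methylbut-2-enyloxy)-2-(SEM-oxy)phenyl]-7-(SEM-oxy)-3,4-dihydro-2H-chromene | CC(C)=CCOc1ccc([C@@H]2COc3cc(OCOCC[Si](C)(C)C)ccc3C2)c(OCOCC[Si](C)(C)C)c1 | intermediate
17 | 6-(2-methylbut-3-en-2-yl)-3-(SEM-oxy)-4-[(3R)-7-(SEM-oxy)-3,4-dihydro-2H-chromen-3-yl]cyclohexa-2,4-dien-1-one (C6 epimers, not isolated) | C=CC(C)(C)C1C=C([C@@H]2COc3cc(OCOCC[Si](C)(C)C)ccc3C2)C(OCOCC[Si](C)(C)C)=CC1=O | intermediate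
18 | 2-(2-methylbut-3-en-2-yl)-5-(SEM-oxy)-4-[(3R)-7-(SEM-oxy)-3,4-dihydro-2H-chromen-3-yl]phenol | C=CC(C)(C)c1cc([C@@H]2COc3cc(OCOCC[Si](C)(C)C)ccc3C2)c(OCOCC[Si](C)(C)C)cc1O | intermediate
19 | (3R)-3-[5-(2-methylbut-3-en-2-yl)-4-(3-methylbut-2-enyloxy)-2-(SEM-oxy)phenyl]-7-(SEM-oxy)-3,4-dihydro-2H-chromene | C=CC(C)(C)c1cc([C@@H]2COc3cc(OCOCC[Si](C)(C)C)ccc3C2)c(OCOCC[Si](C)(C)C)cc1OCC=C(C)C | intermediate
20 | manuifolin D, (3R)-3-[2-hydroxy-5-(2-methylbut-3-en-2-yl)-4-(3-methylbut-2-enyloxy)phenyl]-3,4-dihydro-2H-chromen-7-ol | C=CC(C)(C)c1cc([C@@H]2COc3cc(O)ccc3C2)c(O)cc1OCC=C(C)C | target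

**Count**
Total steps: 15. Longest linear sequence: 13 steps (from 5 through steps 3–15).

**Steps most likely to fail**

Step 8. The ligand may discriminate the enantiotopic hydroxymethyl groups poorly next to the bulky ortho-SEM-oxyaryl group, and slow activation of the electron-rich C–Br bond may allow protodebromination. Fallback by classical resolution, setting out from 10 and coming back at 11: diol 10 is cyclised with an achiral catalyst (CuI, 3,4,7,8-tetramethyl-1,10-phenanthroline, Cs2CO3, toluene, 100 °C) to the racemic [3-aryl-7-(SEM-oxy)chroman-3-yl]methanol F1. This is acylated with (1S)-(−)-camphanic chloride (Et3N, DMAP, CH2Cl2), and the diastereomeric esters are separated by chromatography or crystallisation. The (1S,4R)-camphanate of the (R)-alcohol F2 is methanolysed (K2CO3, MeOH) to give 11.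

Step 10. CO extrusion at the neopentyl, fully substituted centre may be slow, and β-hydride or β-aryloxy elimination from the tertiary alkyl–rhodium hydride could unsaturate or open the pyran ring or erode the configuration. Fallback that sets C3 as a tertiary centre directly, setting out from 4 (with 8) and coming back at 13: malonate 4 is saponified and decarboxylated (KOH, EtOH–H2O, then mild acid and gentle warming) to 2-[4-(benzyloxy)-2-(SEM-oxy)phenyl]acetic acid F3. The acid is converted through its mixed pivalic anhydride (PivCl, Et3N, THF; then (R)-4-benzyl-1,3-oxazolidin-2-one, LiCl) into the N-acyl oxazolidinone F4. Evans alkylation of its sodium Z-enolate (NaHMDS, THF, −78 °C) with bromide 8, anti to the benzyl group, should give the (2R)-alkylated imide F5. LiBH4 (THF–MeOH, 0 °C) releases the auxiliary and gives (2R)-2-[4-(benzyloxy)-2-(SEM-oxy)phenyl]-3-[2-bromo-4-(SEM-oxy)phenyl]propan-1-ol F6. An achiral intramolecular Ullmann-type O-arylation (CuI, 3,4,7,8-tetramethyl-1,10-phenanthroline, Cs2CO3, toluene, 110 °C) closes the same O1–C8a bond to give 13.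

Step 13. The allyl group may migrate in part to C3', the tert-allyl group may isomerise on prolonged heating (abnormal Claisen), the ortho-allylphenol may cyclise, or the prenyl group may be lost thermally. Fallback by cross-coupling, setting out from 14 and coming back at 18 (step 12 is then skipped): phenol 14 is brominated ortho to the free hydroxyl and para to the SEM ether (NBS, CH2Cl2, −78 → 0 °C) to 2-bromo-5-(SEM-oxy)-4-[(3R)-7-(SEM-oxy)-3,4-dihydro-2H-chromen-3-yl]phenol F7. A ligand-controlled γ-selective Suzuki–Miyaura coupling with 3-methylbut-2-enylboronic acid pinacol ester (Pd precatalyst with a bulky biarylphosphine, aqueous K3PO4, THF, 40–70 °C) then installs the 1,1-dimethylallyl group at C5' and gives 18.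

**Further compounds**
F1 | step 8 | racemic [3-[4-(benzyloxy)-2-(SEM-oxy)phenyl]-7-(SEM-oxy)-3,4-dihydro-2H-chromen-3-yl]methanol | OCC1(c2ccc(OCc3ccccc3)cc2OCOCC[Si](C)(C)C)COc2cc(OCOCC[Si](C)(C)C)ccc2C1
F2 | step 8 | [(3S)-3-[4-(benzyloxy)-2-(SEM-oxy)phenyl]-7-(SEM-oxy)-3,4-dihydro-2H-chromen-3-yl]methyl (1S,4R)-camphanate | O=C(OC[C@@]1(c2ccc(OCc3ccccc3)cc2OCOCC[Si](C)(C)C)COc2cc(OCOCC[Si](C)(C)C)ccc2C1)[C@@]34CC[C@@](C)(C(=O)O3)C4(C)C
F3 | step 10 | 2-[4-(benzyloxy)-2-(SEM-oxy)phenyl]acetic acid | OC(=O)Cc1ccc(OCc2ccccc2)cc1OCOCC[Si](C)(C)C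
F4 | step 10 | (4R)-4-benzyl-3-{2-[4-(benzyloxy)-2-(SEM-oxy)phenyl]acetyl}-1,3-oxazolidin-2-one | O=C(Cc1ccc(OCc2ccccc2)cc1OCOCC[Si](C)(C)C)N1[C@H](Cc2ccccc2)COC1=O
F5 | step 10 | (4R)-4-benzyl-3-{(2R)-2-[4-(benzyloxy)-2-(SEM-oxy)phenyl]-3-[2-bromo-4-(SEM-oxy)phenyl]propanoyl}-1,3-oxazolidin-2-one | O=C(N1[C@H](Cc2ccccc2)COC1=O)[C@@H](c1ccc(OCc2ccccc2)cc1OCOCC[Si](C)(C)C)Cc1ccc(OCOCC[Si](C)(C)C)cc1Br
F6 | step 10 | (2R)-2-[4-(benzyloxy)-2-(SEM-oxy)phenyl]-3-[2-bromo-4-(SEM-oxy)phenyl]propan-1-ol | OC[C@@H](c1ccc(OCc2ccccc2)cc1OCOCC[Si](C)(C)C)Cc1ccc(OCOCC[Si](C)(C)C)cc1Br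
F7 | step 13 | 2-bromo-5-(SEM-oxy)-4-[(3R)-7-(SEM-oxy)-3,4-dihydro-2H-chromen-3-yl]phenol | C[Si](C)(C)CCOCOc1cc(O)c(Br)cc1[C@@H]1COc2cc(OCOCC[Si](C)(C)C)ccc2C1
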